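The target is cut at the two aryl–aryl bonds joining C1 and C4 of the central benzene ring to C3 of indole A (6-methoxy) and C3 of indole B (5-hydroxy). Because that ring carries oxygen on C2, C3, C5 and C6 with the indoles para on C1 and C4, it is a disguised 2,3,5,6-tetramethoxy-1,4-benzoquinone. In one flask, two different N-silylated 3-lithioindoles add in turn to the two carbonyl carbons, and SnCl2 then strips both oxygens to restore the benzene ring. The precursors are the tetramethoxyquinone and two 3-lithio-1-(triisopropylsilyl)indoles generated from the bromides, with the phenol of indole B masked as a triisopropylsilyl ether so that one fluoride treatment finishes the synthesis.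

Key step: step 4

Assumption: the two carbinol carbons of intermediate 12 would form as a cis/trans mixture and are left unassigned, because both centres are erased in the same flask and the target has no stereocentre.

Step 1
Reactants: 1 chloranil (2,3,5,6-tetrachloro-1,4-benzoquinone)
Product: 2 2,3,5,6-tetramethoxy-1,4-benzoquinone
Conditions: NaOMe (4.4 equiv), MeOH, 0 °C → reflux
Reagents that add atoms: sodium methoxide, C[O-].[Na+]
Why: Four successive addition–elimination reactions (vinylogous nucleophilic acyl substitution) of methoxide at the chlorine-bearing quinone carbons should replace all four chlorides, since each of these carbons is the β-position of an enone and behaves as a vinylogous acid chloride.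

Step 2
Reactants: 3 6-methoxyindole
Product: 5 3-bromo-6-methoxy-1-(triisopropylsilyl)indole, via 6-methoxy-1-(triisopropylsilyl)indole 4 (not isolated)
Conditions: NaH (1.05 equiv), THF, 0 °C → rt; TIPSCl (1.1 equiv); then NBS (1.0 equiv), −78 °C → rt
Reagents that add atoms: triisopropylsilyl chloride, CC(C)[Si](Cl)(C(C)C)C(C)C; N-bromosuccinimide, O=C1CCC(=O)N1Br
Why: N-deprotonation and silylation followed in the same flask by electrophilic aromatic bromination with NBS should give the 3-bromide only, because the bulky N-silyl group screens C2 and leaves the enamine-like C3 as the most nucleophilic position, as in the standard preparation of 3-bromo-1-silylindoles.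

Step 3
Reactants: 6 5-hydroxyindole
Product: 8 3-bromo-1-(triisopropylsilyl)-5-(triisopropylsilyloxy)indole, via 1-(triisopropylsilyl)-5-(triisopropylsilyloxy)indole 7 (not isolated)
Conditions: NaH (2.1 equiv), THF, 0 °C → rt; TIPSCl (2.2 equiv), rt; then NBS (1.0 equiv), −78 °C → rt
Reagents that add atoms: triisopropylsilyl chloride, CC(C)[Si](Cl)(C(C)C)C(C)C; N-bromosuccinimide, O=C1CCC(=O)N1Br
Why: The same silylation–bromination sequence applied to the phenoxide–indolide dianion should silylate both O and N with two equivalents of TIPSCl before NBS brominates C3 by electrophilic aromatic substitution, C2 and C7 being screened by the N-silyl group and C4 and C6 by the silyl ether.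

Step 4
Reactants: 2 2,3,5,6-tetramethoxy-1,4-benzoquinone; 5 3-bromo-6-methoxy-1-(triisopropylsilyl)indole; 8 3-bromo-1-(triisopropylsilyl)-5-(triisopropylsilyloxy)indole
Product: 13 1-[6-methoxy-1-(triisopropylsilyl)indol-3-yl]-4-[1-(triisopropylsilyl)-5-(triisopropylsilyloxy)indol-3-yl]-2,3,5,6-tetramethoxybenzene, via 3-lithio-6-methoxy-1-(triisopropylsilyl)indole 9 (not isolated), via 3-lithio-1-(triisopropylsilyl)-5-(triisopropylsilyloxy)indole 10 (not isolated), via mono-adduct lithium alkoxide 11 (not isolated), via bis-adduct dilithium dialkoxide 12 (not isolated)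
Conditions: 5, t-BuLi (2.0 equiv), THF, −78 °C, then added slowly to 2 (1.1 equiv), THF, −78 °C; 8, t-BuLi (2.0 equiv), THF, −78 °C, then added (1.5 equiv), −78 → 0 °C; then SnCl2·2H2O (divalent tin, 4 equiv), 1 M aq HCl, THF, 0 °C → rt
Reagents that add atoms: none
Why: Bromine–lithium exchange gives the C3-lithioindoles 9 and 10, whose bulky N-silyl groups prevent migration of the metal to C2; 9 adds to one carbonyl carbon of 2 to give alkoxide 11, whose remaining carbonyl is a doubly vinylogous ester beside an anionic oxygen and is far less electrophilic than the quinone, so the different nucleophile 10 can be delivered afterwards to form dialkoxide 12. On acidification in the presence of SnCl2 each doubly allylic, indolyl-stabilised carbinol ionises and two-electron reduction expels both oxygens, the formation of the electron-rich benzene ring driving the reaction for the cis and the trans diol alike. The closest known reaction type is the stepwise 1,2-addition of two different aryllithiums to a 1,4-benzoquinone or acenequinone followed by SnCl2 reductive aromatisation of the cyclohexadiene-1,4-diol. No ring closes and no stereocentre survives, since the two carbinol centres of 12 form without control and are both erased. The step needs mono- before bis-addition, secured by slow addition of 9 to a slight excess of 2 at −78 °C and by the deactivated alkoxide 11, and it needs carbonyl attack in preference to conjugate addition with methoxide loss or electron transfer, secured by the hard lithium reagent at low temperature (which attacks vinylogous esters at the carbonyl carbon) and by the four donor methoxy groups that lower the reduction potential of 2. Because both aryl–aryl bonds are made at sp2 carbonyl carbons before the ring is aromatic, the crowding of a coupling between two flanking methoxy groups is avoided.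

Step 5
Reactants: 13 1-[6-methoxy-1-(triisopropylsilyl)indol-3-yl]-4-[1-(triisopropylsilyl)-5-(triisopropylsilyloxy)indol-3-yl]-2,3,5,6-tetramethoxybenzene
Product: 14 3-[4-(6-methoxy-1H-indol-3-yl)-2,3,5,6-tetramethoxyphenyl]-1H-indol-5-ol
Conditions: Bu4NF (3.5 equiv), AcOH (3.5 equiv), THF, 0 °C → rt, argon
Reagents that add atoms: none
Why: Fluoride-induced desilylation, driven by the strong Si–F bond, should cleave the two N–Si bonds and the aryl O–Si bond in one operation, and the acetic acid buffer protonates the indolide and phenoxide as they form so that the oxidation-prone 5-hydroxyindole is not left as its anion.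

Compound list
1 | chloranil (2,3,5,6-tetrachloro-1,4-benzoquinone) | O=C1C(Cl)=C(Cl)C(=O)C(Cl)=C1Cl | starting material
2 | 2,3,5,6-tetramethoxy-1,4-benzoquinone | COC1=C(OC)C(=O)C(OC)=C(OC)C1=O | intermediate
3 | 6-methoxyindole | COc1ccc2cc[nH]c2c1 | starting material
4 | 6-methoxy-1-(triisopropylsilyl)indole | COc1ccc2ccn([Si](C(C)C)(C(C)C)C(C)C)c2c1 | intermediate (not isolated)
5 | 3-bromo-6-methoxy-1-(triisopropylsilyl)indole | COc1ccc2c(Br)cn([Si](C(C)C)(C(C)C)C(C)C)c2c1 | intermediate
6 | 5-hydroxyindole | Oc1ccc2[nH]ccc2c1 | starting material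
7 | 1-(triisopropylsilyl)-5-(triisopropylsilyloxy)indole | CC(C)[Si](Oc1ccc2c(ccn2[Si](C(C)C)(C(C)C)C(C)C)c1)(C(C)C)C(C)C | intermediate (not isolated)
8 | 3-bromo-1-(triisopropylsilyl)-5-(triisopropylsilyloxy)indole | CC(C)[Si](Oc1ccc2c(c(Br)cn2[Si](C(C)C)(C(C)C)C(C)C)c1)(C(C)C)C(C)C | intermediate
9 | 3-lithio-6-methoxy-1-(triisopropylsilyl)indole | [Li]c1cn([Si](C(C)C)(C(C)C)C(C)C)c2cc(OC)ccc12 | intermediate (not isolated)
10 | 3-lithio-1-(triisopropylsilyl)-5-(triisopropylsilyloxy)indole | [Li]c1cn([Si](C(C)C)(C(C)C)C(C)C)c2ccc(O[Si](C(C)C)(C(C)C)C(C)C)cc12 | intermediate (not isolated)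
11 | lithium 1-[6-methoxy-1-(triisopropylsilyl)indol-3-yl]-2,3,5,6-tetramethoxy-4-oxocyclohexa-2,5-dien-1-olate | COC1=C(OC)C(O[Li])(c2cn([Si](C(C)C)(C(C)C)C(C)C)c3cc(OC)ccc23)C(OC)=C(OC)C1=O | intermediate (not isolated)
12 | dilithium 1-[6-methoxy-1-(triisopropylsilyl)indol-3-yl]-4-[1-(triisopropylsilyl)-5-(triisopropylsilyloxy)indol-3-yl]-2,3,5,6-tetramethoxycyclohexa-2,5-diene-1,4-diolate (cis/trans mixture) | COC1=C(OC)C(O[Li])(c2cn([Si](C(C)C)(C(C)C)C(C)C)c3cc(OC)ccc23)C(OC)=C(OC)C1(O[Li])c1cn([Si](C(C)C)(C(C)C)C(C)C)c2ccc(O[Si](C(C)C)(C(C)C)C(C)C)cc12 | intermediate (not isolated)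
13 | 1-[6-methoxy-1-(triisopropylsilyl)indol-3-yl]-4-[1-(triisopropylsilyl)-5-(triisopropylsilyloxy)indol-3-yl]-2,3,5,6-tetramethoxybenzene | COc1ccc2c(-c3c(OC)c(OC)c(-c4cn([Si](C(C)C)(C(C)C)C(C)C)c5ccc(O[Si](C(C)C)(C(C)C)C(C)C)cc45)c(OC)c3OC)cn([Si](C(C)C)(C(C)C)C(C)C)c2c1 | intermediate
14 | 3-[4-(6-methoxy-1H-indol-3-yl)-2,3,5,6-tetramethoxyphenyl]-1H-indol-5-ol | COc1ccc2c(-c3c(OC)c(OC)c(-c4c[nH]c5ccc(O)cc45)c(OC)c3OC)c[nH]c2c1 | target

Total step count: 5
Longest linear sequence: 3 steps (3 → 5 → 13 → 14; the branches from 1 and from 6 are equally long)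

Steps most likely to fail

Step 4. The first addition may run on to the symmetrical bis-adduct. The lithioindole may also transfer an electron to the quinone instead of adding, or the second addition may stall at the deactivated alkoxide 11. In the acidic reduction, hydrolysis of the methoxy enol ethers may outrun the removal of the two oxygens by tin. The fallback sets out from 2, 5 and 8 and comes back at 13 by two Suzuki–Miyaura couplings. Quinone 2 would be reduced with Na2S2O4 in EtOAc/water to 2,3,5,6-tetramethoxybenzene-1,4-diol F1 and converted with Tf2O and pyridine into 2,3,5,6-tetramethoxy-1,4-phenylene bis(trifluoromethanesulfonate) F2. Bromide 5 would be lithiated as in step 4 and quenched with 2-isopropoxy-4,4,5,5-tetramethyl-1,3,2-dioxaborolane to give 6-methoxy-3-(4,4,5,5-tetramethyl-1,3,2-dioxaborolan-2-yl)-1-(triisopropylsilyl)indole F3. Coupling of F3 with an excess of F2 (Pd(OAc)2, SPhos, K3PO4, toluene, 90 °C) should give 4-[6-methoxy-1-(triisopropylsilyl)indol-3-yl]-2,3,5,6-tetramethoxyphenyl trifluoromethanesulfonate F4. The boronate made in the same way from 8, 3-(4,4,5,5-tetramethyl-1,3,2-dioxaborolan-2-yl)-1-(triisopropylsilyl)-5-(triisopropylsilyloxy)indole F5, would then be coupled with F4 under the same conditions to give 13.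

Step 3. Silylation of the sparingly soluble dianion may stay incomplete at nitrogen, so that NBS meets N–H indole and over-brominates or oxidises it, or bromine may enter the activated benzo ring. The fallback sets out from 6 and comes back at 14, carrying the phenol as a benzyl ether so that only one anion has to be silylated. Phenol-selective O-benzylation of 6 (BnBr, K2CO3, acetone, reflux) would give 5-benzyloxyindole F6. NaH/TIPSCl would give 5-benzyloxy-1-(triisopropylsilyl)indole F7, and NBS would then give 5-benzyloxy-3-bromo-1-(triisopropylsilyl)indole F8. In step 4, F8 would take the place of 8: exchange to 5-benzyloxy-3-lithio-1-(triisopropylsilyl)indole F9, addition to 11 to give dilithium 1-[5-benzyloxy-1-(triisopropylsilyl)indol-3-yl]-4-[6-methoxy-1-(triisopropylsilyl)indol-3-yl]-2,3,5,6-tetramethoxycyclohexa-2,5-diene-1,4-diolate F10, and SnCl2/HCl reduction to 1-[5-benzyloxy-1-(triisopropylsilyl)indol-3-yl]-4-[6-methoxy-1-(triisopropylsilyl)indol-3-yl]-2,3,5,6-tetramethoxybenzene F11. Bu4NF would remove both N-silyl groups to give 5-benzyloxy-3-[4-(6-methoxy-1H-indol-3-yl)-2,3,5,6-tetramethoxyphenyl]-1H-indole F12, and hydrogenolysis (H2, Pd on carbon, EtOAc/MeOH) would cleave the benzyl ether to give 14.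

Step 5. The electron-rich 5-hydroxyindole may be oxidised by air during desilylation, work-up and chromatography, or one hindered silyl group may be cleaved incompletely, leaving a mixture that is hard to purify as the free phenol. The fallback sets out from 13 and comes back at 14 by a trap-and-release sequence. After the fluoride treatment the crude phenol would be acetylated in the same flask (Ac2O, pyridine) to 3-[4-(6-methoxy-1H-indol-3-yl)-2,3,5,6-tetramethoxyphenyl]-1H-indol-5-yl acetate F13, an oxidation-resistant derivative that can be chromatographed free of partly silylated material. Acid-catalysed methanolysis (HCl in MeOH, rt, degassed) would then release 14 without a phenoxide being present.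

Further compounds
F1 | step 4 | 2,3,5,6-tetramethoxybenzene-1,4-diol | COc1c(O)c(OC)c(OC)c(O)c1OC
F2 | step 4 | 2,3,5,6-tetramethoxy-1,4-phenylene bis(trifluoromethanesulfonate) | COc1c(OS(=O)(=O)C(F)(F)F)c(OC)c(OC)c(OS(=O)(=O)C(F)(F)F)c1OC
F3 | step 4 | 6-methoxy-3-(4,4,5,5-tetramethyl-1,3,2-dioxaborolan-2-yl)-1-(triisopropylsilyl)indole | COc1ccc2c(B3OC(C)(C)C(C)(C)O3)cn([Si](C(C)C)(C(C)C)C(C)C)c2c1
F4 | step 4 | 4-[6-methoxy-1-(triisopropylsilyl)indol-3-yl]-2,3,5,6-tetramethoxyphenyl trifluoromethanesulfonate | COc1ccc2c(-c3c(OC)c(OC)c(OS(=O)(=O)C(F)(F)F)c(OC)c3OC)cn([Si](C(C)C)(C(C)C)C(C)C)c2c1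
F5 | step 4 | 3-(4,4,5,5-tetramethyl-1,3,2-dioxaborolan-2-yl)-1-(triisopropylsilyl)-5-(triisopropylsilyloxy)indole | CC(C)[Si](Oc1ccc2c(c(B3OC(C)(C)C(C)(C)O3)cn2[Si](C(C)C)(C(C)C)C(C)C)c1)(C(C)C)C(C)C
F6 | step 3 | 5-benzyloxyindole | c1ccc(COc2ccc3[nH]ccc3c2)cc1
F7 | step 3 | 5-benzyloxy-1-(triisopropylsilyl)indole | CC(C)[Si](n1ccc2cc(OCc3ccccc3)ccc21)(C(C)C)C(C)C
F8 | step 3 | 5-benzyloxy-3-bromo-1-(triisopropylsilyl)indole | CC(C)[Si](n1cc(Br)c2cc(OCc3ccccc3)ccc21)(C(C)C)C(C)C
F9 | step 3 | 5-benzyloxy-3-lithio-1-(triisopropylsilyl)indole | [Li]c1cn([Si](C(C)C)(C(C)C)C(C)C)c2ccc(OCc3ccccc3)cc12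
F10 | step 3 | dilithium 1-[5-benzyloxy-1-(triisopropylsilyl)indol-3-yl]-4-[6-methoxy-1-(triisopropylsilyl)indol-3-yl]-2,3,5,6-tetramethoxycyclohexa-2,5-diene-1,4-diolate | COC1=C(OC)C(O[Li])(c2cn([Si](C(C)C)(C(C)C)C(C)C)c3cc(OC)ccc23)C(OC)=C(OC)C1(O[Li])c1cn([Si](C(C)C)(C(C)C)C(C)C)c2ccc(OCc3ccccc3)cc12
F11 | step 3 | 1-[5-benzyloxy-1-(triisopropylsilyl)indol-3-yl]-4-[6-methoxy-1-(triisopropylsilyl)indol-3-yl]-2,3,5,6-tetramethoxybenzene | COc1ccc2c(-c3c(OC)c(OC)c(-c4cn([Si](C(C)C)(C(C)C)C(C)C)c5ccc(OCc6ccccc6)cc45)c(OC)c3OC)cn([Si](C(C)C)(C(C)C)C(C)C)c2c1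
F12 | step 3 | 5-benzyloxy-3-[4-(6-methoxy-1H-indol-3-yl)-2,3,5,6-tetramethoxyphenyl]-1H-indole | COc1ccc2c(-c3c(OC)c(OC)c(-c4c[nH]c5ccc(OCc6ccccc6)cc45)c(OC)c3OC)c[nH]c2c1
F13 | step 5 | 3-[4-(6-methoxy-1H-indol-3-yl)-2,3,5,6-tetramethoxyphenyl]-1H-indol-5-yl acetate | COc1ccc2c(-c3c(OC)c(OC)c(-c4c[nH]c5ccc(OC(C)=O)cc45)c(OC)c3OC)c[nH]c2c1
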